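## Structural features

The target is a phenylcoumaran (2-aryl-2,3-dihydrobenzofuran) neolignan. Ring A, the benzo ring, is fused through C3a and C7a to a dihydrofuran ring (O1, C2, C3). It carries a methoxy group at C7, next to O1, and an (E)-acrylic acid at C5, para to O1. C2 bears a 4-hydroxy-3,5-dimethoxyphenyl ring and C3 a hydroxymethyl group.

C2 and C3 are the only stereocentres. They are adjacent and (2S,3R), which places the aryl group and the CH2OH arm trans across the five-membered ring.

The fragile points are:
- the C2–O1 bond, a benzylic aryl ether para to an oxygen, which ionises under acid to a quinone-methide-like cation;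
- the free phenol, which is oxidisable and, as its phenoxide, can trigger the same ring opening;
- the C2–H/C3–H pair, which oxidants strip to the benzofuran;
- the acrylic acid double bond, which rules out hydrogenation at any late stage.

Opening at C2 corrects itself, because the trans isomer is the more stable one. The real difficulty is therefore the absolute configuration of C3, a benzylic methine with no neighbouring group to steer a reagent.

The feature the plan exploits is the chain O1–C2–C3–CH2–O. Its two oxygens stand 1,3 to each other and C2 is benzylic and para to an aryl oxygen. The chain is therefore the adduct of a C2=C3 stilbene bond, a formaldehyde-level cation at C3 and the ring A oxygen at C2.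

## Logic of the disconnections

**12 ⇒ 11.** The two O–CH2Ph bonds are cut, one at the phenol oxygen of the C2 aryl ring and one at the primary oxygen of the C3 arm. The primary oxygen must arrive as an ether because the one-carbon electrophile of the key step is an alkoxymethyl cation. Giving the phenol the same group lets one reagent free both. The gain is a precursor whose only acidic group is the carboxylic acid. The forward step must remove benzyl without hydrogen, without ionising C2–O1 and without cleaving a methyl ether.

**11 ⇒ 10.** The acid is traced back to its methyl ester (acyl C–O bond). A free acid would feed protons to the silylium catalyst of the key step, whereas the ester is only a weak Lewis base. The forward hydrolysis is placed before the debenzylation, so that hydroxide never meets a free para-hydroxyphenyl coumaran.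

**10 ⇒ 7 + 8.** O1–C2 and C3–CH2 are cut together. The heteroring and both stereocentres disappear and what remains is 7, flat and achiral, and the one-carbon piece 8. This is the largest simplification in the plan. The forward step must attack through C3 and not C2, choose one face of the alkene under catalyst control, close the ring trans, and leave the acrylate and the electron-rich rings alone.

**7 ⇒ 6.** The O–Si bond is cut. The oxygen has to enter the key step as a silyl ether, which is aprotic, still nucleophilic, and gives a silylium ion back to the catalyst when it has done its work. The forward step is the silylation of a phenol with two ortho substituents.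

**6 ⇒ 2 + 5.** The aryl–vinyl bond (C3a–C3) is cut. Ring A then arrives complete, with its acrylate, its oxygen pattern and an iodide ortho to the phenol, and the other half is a simple styrene. The forward coupling must arylate the terminal alkene carbon, give the (E) geometry and leave the acrylate of 2 alone.

**2 ⇒ 1.** The acrylate Cα=Cβ bond is cut back to the aldehyde. The forward olefination must tolerate a free, rather acidic phenol, which argues for a base-free ylide rather than a phosphonate anion.

**5 ⇒ 4 ⇒ 3.** The vinyl C=C bond is cut back to the aldehyde, and then the O–benzyl bond to the phenol. Both forward steps are routine, and 3 already has the complete oxygen pattern of the C2 aryl ring.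

## Other disconnections considered

**Alternative 1:** The cut is the C2–aryl bond, after the C3–CH2 bond has been made through a fused cyclopropane.
- Forward step: 5-bromo-7-methoxybenzofuran A1 and ethyl diazoacetate A2 would react under CuOTf and a chiral bis(oxazoline). The carbene on monovalent copper adds across C2=C3 to give the exo cyclopropane A3, whose ring-fusion carbon next to ring A already has the configuration of C3 of the target. A Lewis acid would then open the donor–acceptor cyclopropane at the oxygen-bearing carbon, and an arene such as 2,6-dimethoxyphenol A4 would attack C2 through its para position, anti to the C3 arm.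
- In favour: the enantioselective step belongs to a well-established reaction type for furans and benzofurans, so on precedent for the stereo-defining step this alternative is the better one. A4 could enter without a protecting group. The bromide allows a late Heck reaction for the acrylate.
- Against: the carbene carbon brings its ester with it, so ring opening leaves a two-carbon acetate arm at C3 where the target has CH2OH. The ester carbon would have to be excised (saponification, then a decarboxylative oxygenation), which costs two or three steps of modest reliability. The ring-opened oxocarbenium ion can also lose its C3 proton and aromatise, which would erase the stereocentre in competition with arylation. A1 has to be made as well.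
- Comparison: both plans set C3 by catalyst control and C2 by substrate control. The alternative works on a preformed heteroring and gains no ring. Its first step is better precedented, its second and third less so. It would need roughly nine or ten steps against eight.

**Alternative 2:** The cut is at C2–aryl and C3–CH2 on an intact benzofuran.
- Forward step: 5-(dimethoxymethyl)-7-methoxybenzofuran A5, lithiated at C2, would be combined with the aryl boronic ester A6 to an ate complex. With allyl acetate A7, Pd2(dba)3 and a chiral bisphosphine, the allyl–palladium electrophile attacks C3 while the aryl group shifts from boron to C2, giving A8 with aryl trans to allyl.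
- In favour: three pieces are joined in one flask and both stereocentres come under catalyst control, in a reaction type established for heteroaryl boronate complexes. On convergence and precedent it is the better plan. The benzyl ether could be removed by hydrogenolysis before any acrylate exists, which is gentler than the Lewis acid the chosen plan needs, and this too counts in its favour.
- Against: C2 of A8 is quaternary and carries boron. Boron must be exchanged for hydrogen with retention at a tertiary, benzylic, oxygen-bearing centre, and the stereochemical course of that exchange is uncertain. The allyl group is two carbons too long (isomerisation to propenyl, oxidative cleavage, reduction). The acetal must still be unmasked and olefinated.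
- Comparison: the key step forms two bonds to carbon but closes no ring, and leaves two carbons and a boron to be removed. At least six operations follow it and three or four precede it, about twelve in all against eight.

**Alternative 3:** The cut is the C3–C3a bond, made by ring contraction.
- Forward step: the (S)-flavanone A9 would be treated with PhI(OAc)2 and catalytic H2SO4 in methanol with methyl orthoformate. Trivalent iodine attacks the enol ether at C3, ring carbon C4a migrates from the carbonyl carbon to C3 as the iodane leaves, and the former carbonyl carbon becomes the methyl ester of the trans product A10.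
- In favour: the ring contraction is a known reaction of flavanones, so on precedent for the key step it is the better plan. C3 arrives with exactly one carbon at the ester level, so one reduction gives CH2OH. No benzyl ether is used and the pivalate falls during reduction or saponification, so the end game needs no Lewis acid, another point on which it is better. The step count, about eight, is equal.
- Against: the absolute configuration must come from a separate asymmetric synthesis of A9. C2 of a flavanone with an oxygenated 2-aryl ring racemises readily through the ring-opened chalcone, and the acid of this very step invites that. An electron-rich 2-aryl group also tends to migrate itself or to promote dehydrogenation. That is why the ring must be detuned with a pivalate, and why the outcome with three oxygens on that ring stays uncertain.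
- Comparison: the alternative forms one C–C bond and relays one stereocentre from another that must already be present and must survive. The chosen plan creates the ring, two bonds and both centres from an achiral alkene, but rests on a step without direct precedent.

Key step: step 6

Remarks on the chemistry (assumptions and checks):
- The chiral acid of step 6 is taken to be HN[P(=NSO2CF3)(O2Ar*)]2, where O2Ar* is 3,3′-bis[3,5-bis(trifluoromethyl)phenyl]-1,1′-binaphthalene-2,2′-diolate. It is an imidodiphosphorimidate acid, abbreviated IDPi-H. Which enantiomer favours (2S,3R) cannot be foretold, so a calibration run would settle the choice.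
- In ring A the acrylate at C5 is para to O1 (C7a) and meta to C3a. It weakens ring A as a donor only indirectly, by drawing on the O1 lone pair. The plan therefore also relies on the bulky silyl group, which twists that lone pair out of conjugation.
- Compounds 10 and 12 are both (2S,3R) with the aryl group and the C3 arm trans. No change to the constitution of 7, 10 or 12 was needed.

## Route

Step 1
Reactants: 1 5-iodovanillin (4-hydroxy-3-iodo-5-methoxybenzaldehyde)
Product: 2 methyl (E)-3-(4-hydroxy-3-iodo-5-methoxyphenyl)acrylate
Conditions: Ph3P=CHCO2Me (1.3 equiv), toluene, 90 °C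
Reagents that add atoms: methyl (triphenylphosphoranylidene)acetate, COC(=O)C=P(c1ccccc1)(c1ccccc1)c1ccccc1
Why: Wittig olefination with a stabilised ylide needs no added base, so the phenol stays protonated and the aldehyde stays electrophilic; the ester-stabilised ylide should give the (E)-acrylate.

Step 2
Reactants: 3 syringaldehyde (4-hydroxy-3,5-dimethoxybenzaldehyde)
Product: 4 4-benzyloxy-3,5-dimethoxybenzaldehyde
Conditions: BnBr, K2CO3, DMF, 60 °C
Reagents that add atoms: benzyl bromide, BrCc1ccccc1
Why: Williamson ether synthesis; the phenoxide, although flanked by two methoxy groups, should be alkylated readily by the unhindered benzylic bromide, and the aldehyde is inert.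

Step 3
Reactants: 4 4-benzyloxy-3,5-dimethoxybenzaldehyde
Product: 5 4-benzyloxy-3,5-dimethoxystyrene
Conditions: Ph3PCH3Br, KOtBu, THF, 0 °C to rt
Reagents that add atoms: methyltriphenylphosphonium bromide, C[P+](c1ccccc1)(c1ccccc1)c1ccccc1.[Br-]
Why: Wittig methylenation of a non-enolisable aromatic aldehyde with the unstabilised ylide; no stereochemistry arises.

Step 4
Reactants: 2 methyl (E)-3-(4-hydroxy-3-iodo-5-methoxyphenyl)acrylate; 5 4-benzyloxy-3,5-dimethoxystyrene
Product: 6 methyl (E)-3-{3-[(E)-2-(4-benzyloxy-3,5-dimethoxyphenyl)vinyl]-4-hydroxy-5-methoxyphenyl}acrylate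
Conditions: Pd(OAc)2 (5 mol %), P(o-tol)3 (10 mol %), Et3N, DMF, 90 °C
Reagents that add atoms: none
Why: Mizoroki–Heck reaction; zerovalent palladium formed from Pd(OAc)2 and the phosphine inserts into the C–I bond of 2, the aryl group adds to the terminal styrene carbon, and syn β-hydride elimination gives the (E)-stilbene. The acrylate of 2, a 1,2-disubstituted electron-poor alkene, should react far more slowly than the terminal styrene.

Step 5
Reactants: 6 methyl (E)-3-{3-[(E)-2-(4-benzyloxy-3,5-dimethoxyphenyl)vinyl]-4-hydroxy-5-methoxyphenyl}acrylate
Product: 7 methyl (E)-3-{3-[(E)-2-(4-benzyloxy-3,5-dimethoxyphenyl)vinyl]-4-(tert-butyldimethylsilyloxy)-5-methoxyphenyl}acrylate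
Conditions: TBSCl, imidazole, DMF, rt to 40 °C
Reagents that add atoms: tert-butyldimethylsilyl chloride, CC(C)(C)[Si](C)(C)Cl
Why: Imidazole-assisted silylation of the phenol gives the aprotic oxygen nucleophile that step 6 needs; the tert-butyldimethylsilyl ether should survive chromatography, and its bulk between two ortho substituents twists the oxygen lone pair out of conjugation with ring A.

Step 6
Reactants: 7 methyl (E)-3-{3-[(E)-2-(4-benzyloxy-3,5-dimethoxyphenyl)vinyl]-4-(tert-butyldimethylsilyloxy)-5-methoxyphenyl}acrylate; 8 benzyl chloromethyl ether
Product: 10 methyl (E)-3-[(2S,3R)-2-(4-benzyloxy-3,5-dimethoxyphenyl)-3-(benzyloxymethyl)-7-methoxy-2,3-dihydrobenzofuran-5-yl]acrylate, via C2 benzylic cation 9 (not isolated)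
Conditions: 8 (1.5 equiv, freshly distilled), HN[P(=NSO2CF3)(O2Ar*)]2 (5 mol %; the enantiomer that gives (2S,3R)-10) pre-silylated with methallyl-SiMe3 (10 mol %), toluene, −60 °C; then Et3N
Reagents that add atoms: none
Why: Proposed new method: the silylated chiral acid (R3Si+ X*−) should abstract chloride from 8 to give the benzyloxymethyl oxocarbenium ion paired with the chiral anion X*−; the C2=C3 bond of 7 attacks it through C3 (C3–CH2 bond), the charge arrives at C2 in cation 9, and the silyl ether oxygen O1 closes the dihydrofuran ring on C2 in a 5-exo capture (the cationic π system lies outside the new ring, as in an addition to a para-quinone methide), after which the silyloxonium ion hands its silyl group to X*− to restart the cycle and chloride leaves as the silyl chloride. The closest known reaction types are silylium–imidodiphosphorimidate additions of one-carbon oxocarbenium and iminium ions to silyl ketene acetals, catalytic asymmetric Prins reactions of aryl alkenes with formaldehyde, and racemic cation–phenol closures to trans-2-aryl-dihydrobenzofurans. C3 is set in the C–C bond-forming event, where the confined chiral anion selects the alkene face that the achiral cation approaches. C2 is set afterwards by substrate control, O1 adding to the planar cation anti to the new C3 substituent; this is also the more stable trans arrangement, so a cis isomer can re-ionise and correct itself. Regioselectivity (attack through C3, not C2) rests on the alkoxy group para to C2, set against a ring A whose silyloxy group is twisted and shares its lone pair with the acrylate para to it. Chemoselectivity rests on the electron-poor acrylate alkene being unreactive and on the pre-silylated, aprotic catalyst offering no proton to the stilbene. Face selectivity can come only from the catalyst.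

Step 7
Reactants: 10 methyl (E)-3-[(2S,3R)-2-(4-benzyloxy-3,5-dimethoxyphenyl)-3-(benzyloxymethyl)-7-methoxy-2,3-dihydrobenzofuran-5-yl]acrylate
Product: 11 (E)-3-[(2S,3R)-2-(4-benzyloxy-3,5-dimethoxyphenyl)-3-(benzyloxymethyl)-7-methoxy-2,3-dihydrobenzofuran-5-yl]acrylic acid
Conditions: LiOH·H2O, THF/MeOH/H2O, rt; then 1 M HCl to pH 3
Reagents that add atoms: lithium hydroxide (hydroxide oxygen), [Li+].[OH-]
Why: Saponification of the methyl cinnamate; benzyl and methyl ethers and both stereocentres (neither is enolisable) are inert, and no free phenol is present that could open the ring as a phenoxide.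

Step 8
Reactants: 11 (E)-3-[(2S,3R)-2-(4-benzyloxy-3,5-dimethoxyphenyl)-3-(benzyloxymethyl)-7-methoxy-2,3-dihydrobenzofuran-5-yl]acrylic acid
Product: 12 (E)-3-[(2S,3R)-2-(4-hydroxy-3,5-dimethoxyphenyl)-3-(hydroxymethyl)-7-methoxy-2,3-dihydrobenzofuran-5-yl]acrylic acid
Conditions: BCl3 (6 equiv), C6HMe5 (6 equiv), CH2Cl2, −78 to −40 °C; then MeOH/CHCl3, aq. NaHCO3, acidify
Reagents that add atoms: none
Why: Lewis-acid debenzylation with a non-basic cation scavenger; BCl3 binds the ether oxygens, the benzyl groups are captured by pentamethylbenzene in a Friedel–Crafts alkylation, and the boron esters are hydrolysed on quench. The aryl benzyl ether, pressed between two methoxy groups, should fall first, and the O–BCl2 group it leaves para to C2 then disfavours ionisation of C2–O1; at this temperature the methyl ethers and the acrylic acid should remain, and neither stereocentre is touched.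

## Compound list

1 | 5-iodovanillin (4-hydroxy-3-iodo-5-methoxybenzaldehyde) | COc1cc(C=O)cc(I)c1O | starting material
2 | methyl (E)-3-(4-hydroxy-3-iodo-5-methoxyphenyl)acrylate | COC(=O)/C=C/c1cc(I)c(O)c(OC)c1 | intermediate
3 | syringaldehyde (4-hydroxy-3,5-dimethoxybenzaldehyde) | COc1cc(C=O)cc(OC)c1O | starting material
4 | 4-benzyloxy-3,5-dimethoxybenzaldehyde | COc1cc(C=O)cc(OC)c1OCc1ccccc1 | intermediate
5 | 4-benzyloxy-3,5-dimethoxystyrene | C=Cc1cc(OC)c(OCc2ccccc2)c(OC)c1 | intermediate
6 | methyl (E)-3-{3-[(E)-2-(4-benzyloxy-3,5-dimethoxyphenyl)vinyl]-4-hydroxy-5-methoxyphenyl}acrylate | COC(=O)/C=C/c1cc(OC)c(O)c(/C=C/c2cc(OC)c(OCc3ccccc3)c(OC)c2)c1 | intermediate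
7 | methyl (E)-3-{3-[(E)-2-(4-benzyloxy-3,5-dimethoxyphenyl)vinyl]-4-(tert-butyldimethylsilyloxy)-5-methoxyphenyl}acrylate | COC(=O)/C=C/c1cc(OC)c(O[Si](C)(C)C(C)(C)C)c(/C=C/c2cc(OC)c(OCc3ccccc3)c(OC)c2)c1 | intermediate
8 | benzyl chloromethyl ether | ClCOCc1ccccc1 | starting material
9 | C2 benzylic cation formed by C3 alkoxymethylation of 7 (ion pair with the chiral anion; C3 configured as in 10; not isolated) | COC(=O)/C=C/c1cc(OC)c(O[Si](C)(C)C(C)(C)C)c(c1)[C@@H]([CH+]c1cc(OC)c(OCc2ccccc2)c(OC)c1)COCc1ccccc1 | intermediate
10 | methyl (E)-3-[(2S,3R)-2-(4-benzyloxy-3,5-dimethoxyphenyl)-3-(benzyloxymethyl)-7-methoxy-2,3-dihydrobenzofuran-5-yl]acrylate | COc1cc([C@H]2Oc3c(OC)cc(/C=C/C(=O)OC)cc3[C@@H]2COCc2ccccc2)cc(OC)c1OCc1ccccc1 | intermediate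
11 | (E)-3-[(2S,3R)-2-(4-benzyloxy-3,5-dimethoxyphenyl)-3-(benzyloxymethyl)-7-methoxy-2,3-dihydrobenzofuran-5-yl]acrylic acid | COc1cc([C@H]2Oc3c(OC)cc(/C=C/C(=O)O)cc3[C@@H]2COCc2ccccc2)cc(OC)c1OCc1ccccc1 | intermediate
12 | (E)-3-[(2S,3R)-2-(4-hydroxy-3,5-dimethoxyphenyl)-3-(hydroxymethyl)-7-methoxy-2,3-dihydrobenzofuran-5-yl]acrylic acid | COc1cc([C@H]2Oc3c(OC)cc(/C=C/C(=O)O)cc3[C@@H]2CO)cc(OC)c1O | target

## Step count and least certain steps

Total step count: 8. Longest linear sequence: 7 steps (3 → 4 → 5 → 6 → 7 → 10 → 11 → 12, steps 2 to 8).

**Step 6 (key step, the one that carries the label for a new method).** The most likely failure is poor facial selectivity in the C3–CH2 bond formation. The oxocarbenium ion is small and achiral and the alkene is held in the anion pocket only by weak contacts, so the two faces of the stilbene may be poorly distinguished. Next in likelihood are Friedel–Crafts alkoxymethylation of the two electron-rich rings, attack through C2, and slow turnover because the ester and ether oxygens hold the silylium ion.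

The fallback uses known chemistry, sets out from 4 and comes back at 10:
- 2-[5-Bromo-3-methoxy-2-(methoxymethoxy)phenyl]acetic acid F1, a building block to be prepared separately, is activated as its pivalic mixed anhydride F2 (PivCl, Et3N, THF, −20 °C).
- F2 is joined to lithiated (S)-4-benzyloxazolidin-2-one to give the N-arylacetyl oxazolidinone F3.
- The boron enolate of F3 (Bu2BOTf, i-Pr2NEt, CH2Cl2, −78 °C) adds to 4 in an Evans syn-aldol reaction to give the syn-aldol adduct F4. The auxiliary fixes the carbon that becomes C3.
- LiBH4 (THF/MeOH, 0 °C) removes the auxiliary reductively and gives the 1,3-diol F5.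
- HCl in MeOH removes the methoxymethyl group and ionises the benzylic alcohol. The freed phenol closes the ring on the cation anti to the C3 substituent to give the trans bromo alcohol F6. This is the classical acid closure to phenylcoumarans, and the carbinol configuration is irrelevant.
- O-Benzylation (NaH, BnBr, DMF) gives the bromo dibenzyl ether F7.
- A Heck reaction of F7 with methyl acrylate (Pd(OAc)2, P(o-tol)3, Et3N, DMF, 100 °C) gives 10.

**Step 4.** The most likely failure is arylation at the internal carbon of the electron-rich styrene, which gives the 1,1-diarylethene isomer alongside the stilbene. Turnover may also be sluggish because the phenoxide of 2 binds palladium.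

The fallback sets out from 5 and comes back at 6. Cross-metathesis of 5 with vinylboronic acid pinacol ester (second-generation Grubbs catalyst, CH2Cl2, 40 °C) would give the (E)-styrylboronic acid pinacol ester F8. Suzuki–Miyaura coupling of F8 with 2 (Pd(dppf)Cl2, K2CO3, dioxane/H2O, 80 °C) forms the same aryl–vinyl bond with the position and geometry fixed in advance.

**Step 8.** The most likely failure is loss of chemoselectivity. The C2–O1 bond is itself a benzylic aryl ether and may ionise under BCl3 before the syringyl oxygen is unmasked. The open cation could then be trapped by the scavenger or by chloride, or lose the C3 proton. On warming, a methyl ether next to the freed phenol may also be cleaved.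

The fallback avoids Lewis acid altogether, sets out from 10 and comes back at 12:
- Lemieux–Johnson cleavage of the acrylate double bond (OsO4 cat., NaIO4, 2,6-lutidine, dioxane/H2O) gives the dibenzyl aldehyde F9.
- Hydrogenolysis (H2, Pd/C, EtOAc, rt, stopped at debenzylation) is possible now that no alkene is present and gives the hydroxy aldehyde F10.
- Knoevenagel–Doebner condensation with malonic acid (pyridine, piperidine cat., 70 °C) passes through the arylidenemalonic acid F11, which decarboxylates to 12 directly as the (E)-acid.

## Further compounds

F1 | step 6 | 2-[5-bromo-3-methoxy-2-(methoxymethoxy)phenyl]acetic acid | OC(=O)Cc1cc(Br)cc(OC)c1OCOC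
F2 | step 6 | 2-[5-bromo-3-methoxy-2-(methoxymethoxy)phenyl]acetic pivalic anhydride | CC(C)(C)C(=O)OC(=O)Cc1cc(Br)cc(OC)c1OCOC
F3 | step 6 | (S)-4-benzyl-3-{2-[5-bromo-3-methoxy-2-(methoxymethoxy)phenyl]acetyl}oxazolidin-2-one | O=C(Cc1cc(Br)cc(OC)c1OCOC)N1[C@@H](Cc2ccccc2)COC1=O
F4 | step 6 | (S)-4-benzyl-3-{(2S,3S)-3-(4-benzyloxy-3,5-dimethoxyphenyl)-2-[5-bromo-3-methoxy-2-(methoxymethoxy)phenyl]-3-hydroxypropanoyl}oxazolidin-2-one | O=C(N1[C@@H](Cc2ccccc2)COC1=O)[C@@H](c1cc(Br)cc(OC)c1OCOC)[C@H](O)c1cc(OC)c(OCc2ccccc2)c(OC)c1
F5 | step 6 | (1S,2R)-1-(4-benzyloxy-3,5-dimethoxyphenyl)-2-[5-bromo-3-methoxy-2-(methoxymethoxy)phenyl]propane-1,3-diol | OC[C@@H](c1cc(Br)cc(OC)c1OCOC)[C@H](O)c1cc(OC)c(OCc2ccccc2)c(OC)c1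
F6 | step 6 | [(2S,3R)-2-(4-benzyloxy-3,5-dimethoxyphenyl)-5-bromo-7-methoxy-2,3-dihydrobenzofuran-3-yl]methanol | COc1cc([C@H]2Oc3c(OC)cc(Br)cc3[C@@H]2CO)cc(OC)c1OCc1ccccc1
F7 | step 6 | (2S,3R)-2-(4-benzyloxy-3,5-dimethoxyphenyl)-3-(benzyloxymethyl)-5-bromo-7-methoxy-2,3-dihydrobenzofuran | COc1cc([C@H]2Oc3c(OC)cc(Br)cc3[C@@H]2COCc2ccccc2)cc(OC)c1OCc1ccccc1
F8 | step 4 | (E)-2-[2-(4-benzyloxy-3,5-dimethoxyphenyl)vinyl]-4,4,5,5-tetramethyl-1,3,2-dioxaborolane | COc1cc(/C=C/B2OC(C)(C)C(C)(C)O2)cc(OC)c1OCc1ccccc1
F9 | step 8 | (2S,3R)-2-(4-benzyloxy-3,5-dimethoxyphenyl)-3-(benzyloxymethyl)-7-methoxy-2,3-dihydrobenzofuran-5-carbaldehyde | COc1cc([C@H]2Oc3c(OC)cc(C=O)cc3[C@@H]2COCc2ccccc2)cc(OC)c1OCc1ccccc1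
F10 | step 8 | (2S,3R)-2-(4-hydroxy-3,5-dimethoxyphenyl)-3-(hydroxymethyl)-7-methoxy-2,3-dihydrobenzofuran-5-carbaldehyde | COc1cc([C@H]2Oc3c(OC)cc(C=O)cc3[C@@H]2CO)cc(OC)c1O
F11 | step 8 | 2-{[(2S,3R)-2-(4-hydroxy-3,5-dimethoxyphenyl)-3-(hydroxymethyl)-7-methoxy-2,3-dihydrobenzofuran-5-yl]methylene}malonic acid | COc1cc([C@H]2Oc3c(OC)cc(C=C(C(=O)O)C(=O)O)cc3[C@@H]2CO)cc(OC)c1O
A1 | alternative 1 | 5-bromo-7-methoxybenzofuran | COc1cc(Br)cc2ccoc12
A2 | alternative 1 | ethyl diazoacetate | CCOC(=O)C=[N+]=[N-]
A3 | alternative 1 | ethyl exo-5-bromo-3-methoxy-1a,6b-dihydro-1H-cyclopropa[b][1]benzofuran-1-carboxylate (single enantiomer) | CCOC(=O)[C@H]1[C@@H]2Oc3c(OC)cc(Br)cc3[C@H]12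
A4 | alternative 1 | 2,6-dimethoxyphenol | COc1cccc(OC)c1O
A5 | alternative 2 | 5-(dimethoxymethyl)-7-methoxybenzofuran | COC(OC)c1cc(OC)c2occc2c1
A6 | alternative 2 | 2-(4-benzyloxy-3,5-dimethoxyphenyl)-4,4,5,5-tetramethyl-1,3,2-dioxaborolane | COc1cc(B2OC(C)(C)C(C)(C)O2)cc(OC)c1OCc1ccccc1
A7 | alternative 2 | allyl acetate | CC(=O)OCC=C
A8 | alternative 2 | 2-[3-allyl-2-(4-benzyloxy-3,5-dimethoxyphenyl)-5-(dimethoxymethyl)-7-methoxy-2,3-dihydrobenzofuran-2-yl]-4,4,5,5-tetramethyl-1,3,2-dioxaborolane (aryl trans to allyl, single enantiomer) | COc1cc([C@@]2(B4OC(C)(C)C(C)(C)O4)Oc3c(OC)cc(C(OC)OC)cc3[C@@H]2CC=C)cc(OC)c1OCc1ccccc1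
A9 | alternative 3 | (S)-6-bromo-2-[3,5-dimethoxy-4-(pivaloyloxy)phenyl]-8-methoxychroman-4-one | O=C1C[C@@H](c2cc(OC)c(OC(=O)C(C)(C)C)c(OC)c2)Oc2c(OC)cc(Br)cc12
A10 | alternative 3 | methyl (2S,3S)-5-bromo-2-[3,5-dimethoxy-4-(pivaloyloxy)phenyl]-7-methoxy-2,3-dihydrobenzofuran-3-carboxylate (trans) | COc1cc([C@H]2Oc3c(OC)cc(Br)cc3[C@@H]2C(=O)OC)cc(OC)c1OC(=O)C(C)(C)C
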